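**Retrosynthetic overview**

- The last C–C bonds made are those of the cyclohexene in which aroyl and C6‑aryl are trans (ring A): an intramolecular Diels–Alder reaction of a seco chalcone–diene closes ring A and the 12‑membered ring together.
- The seco compound comes from a cis‑fused aryl lactone of the other cyclohexene (ring B) by aryllithium opening (aryl ketone) and carbonylative Stille coupling (enone).
- Ring B is not made as a six‑membered ring. A donor–acceptor vinylcyclobutane, from a (2+2) cycloaddition of a 7‑silyloxycoumarin and a silyl dienol ether, is expanded by two carbons and arylated with 4‑bromoresorcinol in the same flask.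
- Enabling feature: in ring B the carbonyl carbon on C1 and the 2‑hydroxyaryl group on C6 are cis, so they can be tied as a six‑membered aryl lactone. Its carbonyl (on cyclobutane C2a) and the silyloxyvinyl group on C2 make the C2–C2a bond a push–pull bond, and the flat lactone allows only cis reclosure.
- Order of ring formation: cyclobutane → cyclohexene ring B (ring expansion) → cyclohexene ring A together with the macrocycle.

Key step: step 4

Assumption: the sense of induction of the oxazaborolidine (step 3) is taken as needed for the drawn configurations; if it is opposite on these substrates, the antipodal ligand is used. The sense of induction of the VANOL borate (step 12) is to be established on the first run.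

Abbreviations: TIPS = tri(propan‑2‑yl)silyl, TBS = tert‑butyl(dimethyl)silyl. Ring A: aroyl/C6‑aryl trans, (1S,2R,6R). Ring B: aroyl/C6‑aryl cis, (1R,2R,6R).

Step 1
Reactants: 1 7-hydroxy-2H-chromen-2-one (umbelliferone)
Product: 2 7-(TIPS-oxy)-2H-chromen-2-one
Conditions: TIPSCl, imidazole, DMF, 25 °C
Reagents that add atoms: chlorotri(propan-2-yl)silane, CC(C)[Si](Cl)(C(C)C)C(C)C
Why: Imidazole-assisted silylation of the phenol gives an ether that should survive Lewis acid, organolithium and palladium steps and leave with fluoride at the end.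

Step 2
Reactants: 3 3-methylbut-2-enal
Product: 4 tert-butyl(dimethyl){[(1E)-3-methylbuta-1,3-dien-1-yl]oxy}silane
Conditions: TBSOTf, Et3N, Et2O, 0 → 25 °C
Reagents that add atoms: tert-butyl(dimethyl)silyl trifluoromethanesulfonate, CC(C)(C)[Si](C)(C)OS(=O)(=O)C(F)(F)F
Why: O-silylation of the enal and γ-deprotonation (vinylogous silyl enol ether formation) should give the 1-silyloxydiene, E because the s-trans enal is silylated.

Step 3
Reactants: 2 7-(TIPS-oxy)-2H-chromen-2-one; 4 silyl dienol ether
Product: 5 (2aR,8bR)-2-[(E)-2-(TBS-oxy)ethenyl]-2-methyl-6-(TIPS-oxy)-1,2,2a,8b-tetrahydro-3H-cyclobuta[c]chromen-3-one (cis-fused; both C2 epimers)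
Conditions: oxazaborolidine from (S)-α,α-diphenylprolinol and 2-methylphenylboronic acid (25 mol%), AlBr3 (20 mol%), CH2Cl2, −78 °C
Reagents that add atoms: none
Why: Proposed new method: the AlBr3-activated oxazaborolidine binds the lactone carbonyl of 2 and shields one face of C3=C4, the CH2 terminus of the s-trans dienol ether adds to C4 (vinylogous Mukaiyama–Michael addition), and because the resulting 1-silyloxyallyl cation is formed with its oxygen-bearing terminus turned away from the new bond, the boron enolate can reach only the near, methyl-bearing carbon, so the zwitterion should collapse to the cis-fused cyclobutane (C8b set by the catalyst, C2a by the ring fusion, C2 a mixture that converges later); the closest known reactions are the Lewis-acid- and Tf2NH-catalysed (2+2) cycloadditions of silyl enol ethers with α,β-unsaturated esters, including the enantioselective oxazaborolidine–AlBr3 version, and the face-selective binding of coumarins by this catalyst in photocycloadditions; any adduct that closes directly to the six-membered ring is compound 7 and enters step 4.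

Step 4
Reactants: 5 vinylcyclobutane lactone; 6 4-bromobenzene-1,3-diol
Product: 8 (6aR,7R,10aR)-7-(5-bromo-2,4-dihydroxyphenyl)-9-methyl-3-(TIPS-oxy)-6a,7,10,10a-tetrahydro-6H-benzo[c]chromen-6-one, via ring-expanded allylic silyl ether 7 (not isolated)
Conditions: BF3·OEt2 (1.5 equiv), 2,6-di-tert-butylpyridine (0.2 equiv), CH2Cl2, −78 → −30 °C; then 6 (3 equiv, in Et2O), −30 → 0 °C
Reagents that add atoms: none
Why: Proposed new method: BF3 on the lactone carbonyl heterolyses the push–pull C2–C2a bond of the cyclobutane (lactone enolate plus 1-silyloxyallyl cation, ionised from the rotamer whose vinyl group lies syn to C1) and the enolate recloses on the oxygen-bearing allyl terminus, a net [1,3] shift that expands the four-membered ring to cyclohexene 7 (6-(enolexo)-exo-trig closure on the oxocarbenium carbon of the cation); the closest known reactions are the Lewis-acid-induced zwitterionic rearrangements of 1-silyloxy-1-vinylcyclobutane esters to formal Diels–Alder adducts. The new ring-fusion centre C6a can only be cis, because in the flat benzo-fused lactone enolate the C10 methylene sits over one face of C6a and the four-atom tether cannot reach the other. BF3 then ionises the allylic silyl ether of 7 to a methylcyclohexenyl cation, which 4-bromoresorcinol should capture in a Friedel–Crafts allylation of the cannabidiol type at the secondary terminus C7 and on the convex face anti to the C6 carbonyl on C6a, which sets C7 trans to the lactone. The step needs six- over four-membered reclosure (the cyclobutane reopens, the cyclohexene does not), arylation over proton loss (excess arene, low temperature) and attack through C6 of the resorcinol (C2 lies between two hydroxyls); both C2 epimers of 5 and both C7 epimers of 7 converge on one product.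

Step 5
Reactants: 6 4-bromobenzene-1,3-diol
Product: 9 1-bromo-2,4-bis(TIPS-oxy)benzene
Conditions: TIPSCl (2.4 equiv), imidazole, DMF, 40 °C
Reagents that add atoms: chlorotri(propan-2-yl)silane, CC(C)[Si](Cl)(C(C)C)C(C)C
Why: Standard double silylation of the two phenols.

Step 6
Reactants: 9 1-bromo-2,4-bis(TIPS-oxy)benzene
Product: 10 1-bromo-5-iodo-2,4-bis(TIPS-oxy)benzene
Conditions: N-iodosuccinimide, CF3CO2H (10 mol%), MeCN, 0 → 25 °C
Reagents that add atoms: N-iodosuccinimide, O=C1CCC(=O)N1I
Why: Electrophilic aromatic iodination should go to C5 (para to one silyloxy group, ortho to the other), since C3 lies between two bulky silyl ethers.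

Step 7
Reactants: 11 2-methylbut-1-en-3-yne
Product: 12 4,4,5,5-tetramethyl-2-[(1E)-3-methylbuta-1,3-dien-1-yl]-1,3,2-dioxaborolane
Conditions: pinacolborane, Cp2Zr(H)Cl (5 mol%), Et3N (10 mol%), neat, 60 °C
Reagents that add atoms: pinacolborane, CC1(C)OBOC1(C)C
Why: Zirconium-catalysed syn hydroboration of the terminal alkyne, chemoselective over the 1,1-disubstituted alkene, gives the E dienylboronate.

Step 8
Reactants: 10 bromo iodo arene; 12 dienylboronate
Product: 13 1-bromo-5-[(1E)-3-methylbuta-1,3-dien-1-yl]-2,4-bis(TIPS-oxy)benzene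
Conditions: Pd(PPh3)4 (5 mol%), K3PO4, dioxane/H2O, 60 °C
Reagents that add atoms: none
Why: Suzuki–Miyaura coupling in which oxidative addition into C–I precedes C–Br, with retention of the E geometry.

Step 9
Reactants: 8 lactone; 13 dienyl aryl bromide
Product: 15 [(1R,2R,6R)-2-(5-bromo-2,4-dihydroxyphenyl)-6-(2-hydroxy-4-(TIPS-oxy)phenyl)-4-methylcyclohex-3-en-1-yl]{5-[(1E)-3-methylbuta-1,3-dien-1-yl]-2,4-bis(TIPS-oxy)phenyl}methanone, via aryllithium 14 (not isolated)
Conditions: 13, n-BuLi, THF, −78 °C; 8 pre-treated with NaH (2 equiv), THF, 0 °C, added at −78 °C; 1 M HCl to pH 5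
Reagents that add atoms: none
Why: Bromine–lithium exchange then addition of the aryllithium to the aryl-ester carbonyl opens the lactone to the ketone and a phenoxide; the hindered, α-branched ketone should resist a second addition and the C1 centre is not enolised at −78 °C.

Step 10
Reactants: 9 1-bromo-2,4-bis(TIPS-oxy)benzene; 16 (E)-1,2-bis(tributylstannyl)ethene
Product: 17 tributyl{(E)-2-[2,4-bis(TIPS-oxy)phenyl]ethenyl}stannane
Conditions: 16 (3 equiv), Pd(PPh3)4 (5 mol%), toluene, 100 °C
Reagents that add atoms: none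
Why: Stille mono-coupling (excess distannane) with retention of the E geometry.

Step 11
Reactants: 15 aryl bromide ketone; 17 styrylstannane
Product: 18 seco chalcone–diene (15 with Br replaced by (2E)-3-[2,4-bis(TIPS-oxy)phenyl]prop-2-enoyl)
Conditions: CO (3 bar), PdCl2(PPh3)2 (10 mol%), dioxane, 90 °C
Reagents that add atoms: carbon monoxide, [C-]#[O+]
Why: Carbonylative Stille coupling (oxidative addition, CO insertion, transmetalation with retention of alkene geometry) under neutral conditions, so the ketone α-centre is not epimerised.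

Step 12
Reactants: 18 seco chalcone–diene
Product: 19 pentakis-TIPS ether of the target (ring A (1S,2R,6R), ring B (1R,2R,6R))
Conditions: VANOL, BH3·THF, AcOH (1.2 equiv each, premixed in THF, 25 °C; ligand enantiomer chosen for the (1S,2R,6R) ring A); then 18, PhCF3 (2 mM), 50 °C; aqueous work-up
Reagents that add atoms: none
Why: Intramolecular Diels–Alder reaction of the borate-bound 2'-hydroxychalcone with the aryl diene, a promoter class known for endo- and face-selective cycloadditions in this family including the ring-closing second cycloaddition; the E enone gives aroyl trans to the C6 aryl, the endo mode puts the C2 aryl cis to the aroyl, and the ligand should select the enone face.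

Step 13
Reactants: 19 pentakis-TIPS ether
Product: 20 target CNP0244682.3
Conditions: tetrabutylammonium fluoride (6 equiv), AcOH (6 equiv), THF, 0 → 25 °C
Reagents that add atoms: none
Why: Fluoride cleavage of the five aryl silyl ethers, buffered with acetic acid so that neither ketone α-centre is epimerised.

**Compound list**

1 | 7-hydroxy-2H-chromen-2-one | O=c1ccc2ccc(O)cc2o1 | starting material
2 | 7-(TIPS-oxy)-2H-chromen-2-one | O=c1ccc2ccc(O[Si](C(C)C)(C(C)C)C(C)C)cc2o1 | intermediate
3 | 3-methylbut-2-enal | CC(C)=CC=O | starting material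
4 | tert-butyl(dimethyl){[(1E)-3-methylbuta-1,3-dien-1-yl]oxy}silane | C=C(C)/C=C/O[Si](C)(C)C(C)(C)C | intermediate
5 | (2aR,8bR)-2-[(E)-2-(TBS-oxy)ethenyl]-2-methyl-6-(TIPS-oxy)-1,2,2a,8b-tetrahydro-3H-cyclobuta[c]chromen-3-one (C2 epimers) | O=C1[C@H]2C(C)(/C=C/O[Si](C)(C)C(C)(C)C)C[C@H]2c2ccc(O[Si](C(C)C)(C(C)C)C(C)C)cc2O1 | intermediate
6 | 4-bromobenzene-1,3-diol | Oc1ccc(Br)c(O)c1 | starting material
7 | (6aR,10aR)-7-(TBS-oxy)-9-methyl-3-(TIPS-oxy)-6a,7,10,10a-tetrahydro-6H-benzo[c]chromen-6-one (C7 epimers) | O=C1[C@H]2C(O[Si](C)(C)C(C)(C)C)C=C(C)C[C@H]2c2ccc(O[Si](C(C)C)(C(C)C)C(C)C)cc2O1 | intermediate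
8 | (6aR,7R,10aR)-7-(5-bromo-2,4-dihydroxyphenyl)-9-methyl-3-(TIPS-oxy)-6a,7,10,10a-tetrahydro-6H-benzo[c]chromen-6-one | O=C1[C@H]2[C@@H](C=C(C)C[C@H]2c2ccc(O[Si](C(C)C)(C(C)C)C(C)C)cc2O1)c1cc(Br)c(O)cc1O | intermediate
9 | 1-bromo-2,4-bis(TIPS-oxy)benzene | Brc1ccc(O[Si](C(C)C)(C(C)C)C(C)C)cc1O[Si](C(C)C)(C(C)C)C(C)C | intermediate
10 | 1-bromo-5-iodo-2,4-bis(TIPS-oxy)benzene | Brc1cc(I)c(O[Si](C(C)C)(C(C)C)C(C)C)cc1O[Si](C(C)C)(C(C)C)C(C)C | intermediate
11 | 2-methylbut-1-en-3-yne | C=C(C)C#C | starting material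
12 | 4,4,5,5-tetramethyl-2-[(1E)-3-methylbuta-1,3-dien-1-yl]-1,3,2-dioxaborolane | C=C(C)/C=C/B1OC(C)(C)C(C)(C)O1 | intermediate
13 | 1-bromo-5-[(1E)-3-methylbuta-1,3-dien-1-yl]-2,4-bis(TIPS-oxy)benzene | C=C(C)/C=C/c1cc(Br)c(O[Si](C(C)C)(C(C)C)C(C)C)cc1O[Si](C(C)C)(C(C)C)C(C)C | intermediate
14 | {5-[(1E)-3-methylbuta-1,3-dien-1-yl]-2,4-bis(TIPS-oxy)phenyl}lithium | [Li]c1cc(/C=C/C(C)=C)c(O[Si](C(C)C)(C(C)C)C(C)C)cc1O[Si](C(C)C)(C(C)C)C(C)C | intermediate
15 | [(1R,2R,6R)-2-(5-bromo-2,4-dihydroxyphenyl)-6-(2-hydroxy-4-(TIPS-oxy)phenyl)-4-methylcyclohex-3-en-1-yl]{5-[(1E)-3-methylbuta-1,3-dien-1-yl]-2,4-bis(TIPS-oxy)phenyl}methanone | C=C(C)/C=C/c1cc(c(O[Si](C(C)C)(C(C)C)C(C)C)cc1O[Si](C(C)C)(C(C)C)C(C)C)C(=O)[C@H]1[C@@H](C=C(C)C[C@H]1c1ccc(O[Si](C(C)C)(C(C)C)C(C)C)cc1O)c1cc(Br)c(O)cc1O | intermediate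
16 | (E)-1,2-bis(tributylstannyl)ethene | CCCC[Sn](CCCC)(CCCC)/C=C/[Sn](CCCC)(CCCC)CCCC | starting material
17 | tributyl{(E)-2-[2,4-bis(TIPS-oxy)phenyl]ethenyl}stannane | CCCC[Sn](CCCC)(CCCC)/C=C/c1ccc(O[Si](C(C)C)(C(C)C)C(C)C)cc1O[Si](C(C)C)(C(C)C)C(C)C | intermediate
18 | seco chalcone–diene: 15 with Br replaced by (2E)-3-[2,4-bis(TIPS-oxy)phenyl]prop-2-enoyl; ring B (1R,2R,6R) | C=C(C)/C=C/c1cc(c(O[Si](C(C)C)(C(C)C)C(C)C)cc1O[Si](C(C)C)(C(C)C)C(C)C)C(=O)[C@H]1[C@@H](C=C(C)C[C@H]1c1ccc(O[Si](C(C)C)(C(C)C)C(C)C)cc1O)c1cc(c(O)cc1O)C(=O)/C=C/c1ccc(O[Si](C(C)C)(C(C)C)C(C)C)cc1O[Si](C(C)C)(C(C)C)C(C)C | intermediate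
19 | pentakis-TIPS ether of 20 (free: both hydroxyls of the resorcinol ring on C2 of ring B and the 2-hydroxyl of the aryl on C6 of ring B); ring A (1S,2R,6R), ring B (1R,2R,6R) | CC1=C[C@H]2c3cc(c(O[Si](C(C)C)(C(C)C)C(C)C)cc3O[Si](C(C)C)(C(C)C)C(C)C)C(=O)[C@H]3[C@@H](C=C(C)C[C@H]3c3ccc(O[Si](C(C)C)(C(C)C)C(C)C)cc3O)c3cc(c(O)cc3O)C(=O)[C@H]2[C@H](c2ccc(O[Si](C(C)C)(C(C)C)C(C)C)cc2O[Si](C(C)C)(C(C)C)C(C)C)C1 | intermediate
20 | CNP0244682.3: macrocyclic bis(aryl ketone) of two 2,6-diaryl-4-methylcyclohex-3-en-1-yl units, ring A (1S,2R,6R), ring B (1R,2R,6R), eight free phenols | CC1=C[C@H]2c3cc(c(O)cc3O)C(=O)[C@H]3[C@@H](C=C(C)C[C@H]3c3ccc(O)cc3O)c3cc(c(O)cc3O)C(=O)[C@H]2[C@H](c2ccc(O)cc2O)C1 | target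

**Step count and risks**

Total steps: 13. Longest linear sequence: 7 (steps 1, 3, 4, 9, 11, 12, 13).

Step 4. The cyclohexenyl cation may lose a proton to a conjugated diene faster than the bromoresorcinol captures it, or the silyl enol ether of 5 may be cleaved, or the cyclobutane may revert to coumarin and diene, before productive reclosure. The fallback sets out from 2 and comes back at 8; it keeps the four-to-six ring expansion and moves the arylation to a tertiary allylic alcohol. The (2+2) cycloaddition of 2 with commercial 2-(trimethylsilyloxy)buta-1,3-diene is run with Tf2NH or EtAlCl2, as known for 2-silyloxydienes and unsaturated esters, and the enantiomers are separated on the chiral phase named under step 3. This should give the vinylcyclobutane (2aR,8bR)-2-ethenyl-2-(trimethylsilyloxy)-6-(TIPS-oxy)-1,2,2a,8b-tetrahydro-3H-cyclobuta[c]chromen-3-one F1 as a mixture of C2 epimers. The known Lewis-acid-induced 1,3-shift of such 1-silyloxy-1-vinylcyclobutane esters (same acid, warming to 0 °C) should convert F1 into the cis-fused silyl enol ether (6aS,10aR)-9-(trimethylsilyloxy)-3-(TIPS-oxy)-6a,7,10,10a-tetrahydro-6H-benzo[c]chromen-6-one F2 without loss of the C10a configuration. Saegusa–Ito oxidation with Pd(OAc)2 in MeCN should take F2 on to the enone (6aS,10aR)-3-(TIPS-oxy)-6a,10a-dihydro-6H-benzo[c]chromene-6,9(10H)-dione F3 under neutral conditions. MeLi with CeCl3 (1 equiv, −78 °C) should then add 1,2 to the ketone in preference to the lactone to give the tertiary allylic alcohol (6aS,10aR)-9-hydroxy-9-methyl-3-(TIPS-oxy)-6a,9,10,10a-tetrahydro-6H-benzo[c]chromen-6-one F4 as a mixture of C9 epimers. BF3·OEt2 with 6 ionises F4 to the methylcyclohexenyl cation of the main route, and the cannabidiol-type Friedel–Crafts allylation gives 8.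

Step 3. The chiral Lewis acid may discriminate the faces of C4 poorly on a coumarin that carries a 7-silyloxy donor (uncatalysed background, silyl transfer). The fallback sets out from 2 and 4 and comes back at 5. The cycloaddition is run with the achiral catalyst Tf2NH, established for silyl enol ethers and unsaturated esters, to give racemic cis-fused 2-[(E)-2-(TBS-oxy)ethenyl]-2-methyl-6-(TIPS-oxy)-1,2,2a,8b-tetrahydro-3H-cyclobuta[c]chromen-3-one F5 as the material for resolution. The enantiomers of F5 are separated by preparative chromatography on a cellulose tris(3,5-dimethylphenylcarbamate) phase, and the (2aR,8bR) enantiomer is 5.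

Step 12. The face imposed by the borate may not match the geometry the tether allows, or exo closure and oligomerisation may compete, giving diastereomeric macrocycles. The fallback sets out from 8 and comes back at 19; it sets ring A in an untethered, bimolecular cycloaddition and closes the macrocycle at the aryl ketone. Carbonylative Stille coupling of 8 with 17 (conditions of step 11) gives the lactone chalcone (6aR,7R,10aR)-7-{5-[(2E)-3-(2,4-bis(TIPS-oxy)phenyl)prop-2-enoyl]-2,4-dihydroxyphenyl}-9-methyl-3-(TIPS-oxy)-6a,7,10,10a-tetrahydro-6H-benzo[c]chromen-6-one F6 with the lactone untouched. Intermolecular VANOL-borate Diels–Alder reaction of F6 with diene 13 gives the endo bromo lactone cycloadduct F7 in which ring A is (1S,2R,6R) and carries the 5-bromo-2,4-bis(TIPS-oxy)phenyl group at C2 while the lactone stays intact. The two phenols of F7 are deprotonated with LiN(SiMe3)2. Bromine–lithium exchange with n-BuLi at −100 °C and attack of the aryllithium on the lactone carbonyl (Parham-type cyclisation, high dilution) then close the macrocycle to 19.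

Further compounds
F1 | step 4 | (2aR,8bR)-2-ethenyl-2-(trimethylsilyloxy)-6-(TIPS-oxy)-1,2,2a,8b-tetrahydro-3H-cyclobuta[c]chromen-3-one (C2 epimers) | O=C1[C@H]2C(O[Si](C)(C)C)(C=C)C[C@H]2c2ccc(O[Si](C(C)C)(C(C)C)C(C)C)cc2O1
F2 | step 4 | (6aS,10aR)-9-(trimethylsilyloxy)-3-(TIPS-oxy)-6a,7,10,10a-tetrahydro-6H-benzo[c]chromen-6-one | O=C1[C@H]2CC=C(O[Si](C)(C)C)C[C@H]2c2ccc(O[Si](C(C)C)(C(C)C)C(C)C)cc2O1
F3 | step 4 | (6aS,10aR)-3-(TIPS-oxy)-6a,10a-dihydro-6H-benzo[c]chromene-6,9(10H)-dione | O=C1[C@H]2C=CC(=O)C[C@H]2c2ccc(O[Si](C(C)C)(C(C)C)C(C)C)cc2O1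
F4 | step 4 | (6aS,10aR)-9-hydroxy-9-methyl-3-(TIPS-oxy)-6a,9,10,10a-tetrahydro-6H-benzo[c]chromen-6-one (C9 epimers) | O=C1[C@H]2C=CC(C)(O)C[C@H]2c2ccc(O[Si](C(C)C)(C(C)C)C(C)C)cc2O1
F5 | step 3 | racemic cis-fused 2-[(E)-2-(TBS-oxy)ethenyl]-2-methyl-6-(TIPS-oxy)-1,2,2a,8b-tetrahydro-3H-cyclobuta[c]chromen-3-one | O=C1C2C(C)(/C=C/O[Si](C)(C)C(C)(C)C)CC2c2ccc(O[Si](C(C)C)(C(C)C)C(C)C)cc2O1
F6 | step 12 | (6aR,7R,10aR)-7-{5-[(2E)-3-(2,4-bis(TIPS-oxy)phenyl)prop-2-enoyl]-2,4-dihydroxyphenyl}-9-methyl-3-(TIPS-oxy)-6a,7,10,10a-tetrahydro-6H-benzo[c]chromen-6-one | O=C1[C@H]2[C@@H](C=C(C)C[C@H]2c2ccc(O[Si](C(C)C)(C(C)C)C(C)C)cc2O1)c1cc(c(O)cc1O)C(=O)/C=C/c1ccc(O[Si](C(C)C)(C(C)C)C(C)C)cc1O[Si](C(C)C)(C(C)C)C(C)C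
F7 | step 12 | endo bromo lactone cycloadduct of F6 and 13: ring A (1S,2R,6R) with 5-bromo-2,4-bis(TIPS-oxy)phenyl at C2, 2,4-bis(TIPS-oxy)phenyl at C6 and the lactone of 8 on the aroyl ring | CC1=C[C@@H](c2cc(Br)c(O[Si](C(C)C)(C(C)C)C(C)C)cc2O[Si](C(C)C)(C(C)C)C(C)C)[C@@H](C(=O)c2cc([C@@H]3C=C(C)C[C@H]4c5ccc(O[Si](C(C)C)(C(C)C)C(C)C)cc5OC(=O)[C@@H]34)c(O)cc2O)[C@H](c2ccc(O[Si](C(C)C)(C(C)C)C(C)C)cc2O[Si](C(C)C)(C(C)C)C(C)C)C1
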